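## The problem

The target is a flat, achiral chain of three rings: an oxazole that carries a 4-hydroxyphenyl group at C5, a 3,4,5-trichloropyrrol-2-yl group at C2 and a chlorine at C4. There is no stereocenter, so the task is one of regiochemistry and timing: two inter-ring C–C bonds and four C–Cl bonds. Of the four carbons that must be chlorinated, oxazole C4 is the least nucleophilic. The phenol ring, which must stay free of chlorine, would be the most easily chlorinated ring if left unmasked. The sensitive functions are three:

- the trichloropyrrole, whose N–H is acidic and which over-chlorinates to 2H-pyrroles;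
- the aryl and heteroaryl C–Cl bonds, which rule out hydrogenolysis and dissolving-metal steps;
- the phenol, which needs a mask that withdraws electrons and comes off without reduction.

The enabling feature is that C4 bears a heteroatom next to N3 and so stands at the carboxylic oxidation level. If the chlorine is replaced by a carbonyl oxygen, N3–C4 becomes an imide bond, and O1–C5 becomes a C–O bond to a benzylic carbon that can carry a leaving group. The C5 aryl group also makes the resulting oxazol-4(5H)-one enolisable, so the sp3 centre at C5 is transient, racemic and lost on aromatisation.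

## Retrosynthesis

**11 to 10 (O–S bond).** The phenol of target 11 is unmasked last from its 4-toluenesulfonate 10. A sulfonate is preferred to an ether for three reasons: it deactivates the benzene ring toward electrophilic halogen, it keeps a benzylic bromide on that ring from ionising, and it is cleaved by hydroxide at sulfur without any reductive step. The forward reaction only has to cleave S–O faster than hydroxide attacks the chlorinated heterocycles.

**10 to 9 (three pyrrole C–Cl bonds).** The three chlorines on the pyrrole are removed together, leading back to the 4-chlorooxazole 9 with an unsubstituted pyrrole. The neighbouring choice, carrying a trichlorinated pyrrole through the ring closure, is set aside for two reasons. Three chlorines and an acyl group make the pyrrole N–H about as acidic as an imide N–H, and the resulting pyrrolide could close a six-membered ring onto the benzylic bromide. That choice would also need a separate chlorination and amidation sequence to make the amide. Once oxazole C4 is already chlorinated and the benzene ring is deactivated, only the three pyrrole C–H positions are open to electrophilic chlorine, so the forward step is an exhaustive substitution without a regiochemical question.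

**9 to 8 (C4–Cl to C4=O).** The chlorine at C4 is traced to the carbonyl of the oxazol-4(5H)-one 8, which can react as its 4-hydroxyoxazole tautomer. The competing cut, electrophilic chlorination of a C4–H oxazole, places the hardest chlorination last and in competition with a fully chlorinated pyrrole. The functional-group interchange fixes the position by construction. The forward reaction is a deoxychlorination.

**8 to 6 and 5 (N3–C4 and O1–C5, the key cut).** Opening the imide bond and the benzylic C–O bond of 8 gives 1H-pyrrole-2-carboxamide 6 and racemic 2-bromo-2-[4-(tosyloxy)phenyl]acetyl chloride 5, by way of the open imide 7. Neighbouring cuts are less attractive: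

- cutting C2–O1 and C4–C5 (cyclodehydration of an acylamino ketone) would give a C4–H oxazole;
- cutting the oxazole–pyrrole bond would require a 2-metallated oxazole.

The chosen cut gives one commercial amide and one two-step acid chloride, and delivers the C4 oxygen together with the ring. The forward reaction must acylate the amide nitrogen rather than the pyrrole nitrogen and must close through oxygen.

**5 to 3 (C–Br and acyl C–Cl).** The α-bromo acid chloride 5 comes from 4-(tosyloxy)phenylacetic acid 3 by acid chloride formation (4) and α-bromination. The benzylic, enolisable α-position makes this a standard case. The tosyloxy group protects the ring from bromination.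

**3 to 1 and 2 (O–S bond).** Acid 3 is the sulfonate of commercial 4-hydroxyphenylacetic acid 1 with 4-toluenesulfonyl chloride 2. The phenoxide has to be sulfonylated in the presence of the carboxylate.

## Roads not taken

**Alternative 1:** The pyrrole ring is built last. The cut runs through pyrrole C3–C4 and N1–C5. In the forward direction the oxime A1 of 2-acetyl-5-(4-methoxyphenyl)oxazole reacts with acetylene A2 in a superbasic medium, by O-vinylation, [3,3]-shift and cyclisation, to give the pyrrolyl oxazole A3.
- Merits: the two-carbon unit is the cheapest possible, the oxazole–pyrrole bond is already present as the oxime carbon, and no pyrrole building block is needed.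
- Weak points: the step needs hot superbase and acetylene under pressure, and N-vinylation of the product competes. A1 itself requires a multistep synthesis of a 2-acyloxazole. A3 still lacks all four chlorines, and its anisole ring is more nucleophilic than oxazole C4, so chlorine would enter ortho to the methoxy group before C4 is reached. A Lewis-acid demethylation is also needed at the end.
- Comparison: in ring-forming economy this road is not inferior. The chosen plan sets against it a C4 chlorine fixed by construction and a deactivating phenol mask that keeps the benzene ring out of the halogenations.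

**Alternative 2:** The oxazole is cut at C4–C5 and O1–C2. 4-Hydroxybenzaldehyde A4 and tosylmethyl isocyanide A5 combine under base in an alcohol, with loss of sulfinate, to give 4-(oxazol-5-yl)phenol A6 in one step.
- Merits: this is the shortest access to a 5-aryloxazole and is better than the chosen plan in step count for the oxazole itself.
- Weak points: A6 carries neither the pyrrole nor the C4 substituent. The pyrrole must be attached at C2 through a 2-metallated oxazole, which ring-opens to an isocyano enolate, or by C–H arylation with a labile N-protected 2-halopyrrole. All four chlorines then have to be introduced electrophilically, with the phenol re-protected and oxazole C4 again the last and slowest site.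
- Comparison: the brevity of the first step is real. The chosen plan sets against it that the ring-forming step delivers the pyrrole and the C4 heteroatom at once, leaving only easy pyrrole chlorinations.

**Alternative 3:** The cut is at C2–N3 and O1–C5. The NH-triazole A7, 4-(1H-1,2,3-triazol-4-yl)phenyl 4-methylbenzenesulfonate, is N-acylated by 3,4,5-trichloro-1H-pyrrole-2-carbonyl chloride A8. The acyl triazole opens, extrudes nitrogen on heating and closes through the acyl oxygen to the 2,5-disubstituted oxazole A9.
- Merits: this is the closest rival. It is convergent, uses the same sulfonate mask, forms the same O1–C5 bond, and brings the trichloropyrrole in intact. In that last respect it is better than the chosen plan, which must chlorinate the pyrrole late.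
- Weak points: the one chlorination that remains is the hardest. Oxazole C4 in A9 is flanked by two electron-poor aryl groups, and the fully chlorinated pyrrole is prone to over-chlorination before C4 reacts. The triazole requires azide chemistry. The acylation site on the triazole decides whether ring opening occurs at all, and A8 carries an acidic N–H next to an acid chloride.
- Comparison: the chosen plan accepts three easy late chlorinations in exchange for positional certainty at C4, which comes from a carbonyl rather than from electrophilic substitution.

Key step: step 3

Remark: compound 8 is written as the 5H-oxazol-4-one. It is expected to equilibrate with its achiral 4-hydroxyoxazole tautomer, so it is handled as a racemate whose C5 configuration is of no consequence.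

## Route

Step 1
Reactants: 1 4-hydroxyphenylacetic acid; 2 4-toluenesulfonyl chloride
Product: 3 2-[4-(tosyloxy)phenyl]acetic acid
Conditions: NaOH (aq), THF, 0 °C to rt; then HCl (aq)
Reagents that add atoms: none
Why: Schotten–Baumann sulfonylation; in aqueous NaOH the phenoxide is the only lasting nucleophile for the sulfonyl chloride, any mixed anhydride at the carboxylate hydrolyses back, and acidification returns the free acid.

Step 2
Reactants: 3 2-[4-(tosyloxy)phenyl]acetic acid
Product: 5 racemic 2-bromo-2-[4-(tosyloxy)phenyl]acetyl chloride, via arylacetyl chloride 4 (not isolated)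
Conditions: SOCl2, 70 °C; then NBS, HBr (cat.), SOCl2, 80 °C, dark
Reagents that add atoms: thionyl chloride, O=S(Cl)Cl; N-bromosuccinimide, O=C1CCC(=O)N1Br
Why: Hell–Volhard–Zelinsky α-bromination in its acid chloride variant; the enol of 4 is brominated at the benzylic α-carbon by bromine released from NBS under HBr catalysis, the sulfonate deactivates the ring toward electrophilic bromine, and exclusion of light keeps the tosyl methyl group from radical bromination; the new centre is racemic.

Step 3
Reactants: 6 1H-pyrrole-2-carboxamide; 5 racemic 2-bromo-2-[4-(tosyloxy)phenyl]acetyl chloride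
Product: 8 racemic 2-(1H-pyrrol-2-yl)-5-[4-(tosyloxy)phenyl]oxazol-4(5H)-one, via bromoacyl imide 7 (not isolated)
Conditions: pyridine, CH2Cl2, 0 °C to rt; then NaF, DMF, rt, under argon
Reagents that add atoms: none
Why: The primary amide 6 is N-acylated by 5 with pyridine as HCl acceptor (an initial O-acyl isoimide reaches the same imide by 1,3-acyl shift), which forms N3–C4 and gives imide 7. NaF then removes the imide N–H proton, the most acidic one in 7, and the oxygen of the pyrrole-side carbonyl displaces the benzylic bromide by SN2, which forms O1–C5. The closest known reaction type is the two-stage preparation of 2-aryl-5-alkyloxazol-4(5H)-ones from aryl carboxamides and 2-bromoacyl halides with fluoride-induced closure. The single ring closes 5-exo-tet through oxygen; closure through the imide nitrogen would give a three-membered α-lactam and is excluded by ring size. No stereocenter is set under control: C5 is carried racemic from 5 and becomes trigonal in the 4-hydroxyoxazole tautomer and in step 4. The step needs acylation at the amide nitrogen and not at the pyrrole nitrogen, and O-alkylation and not pyrrole N-alkylation; both follow because the unchlorinated pyrrole N–H is far less acidic than the imide N–H, is not ionised by pyridine or NaF, and is not nucleophilic while protonated. The tosyloxy group keeps the benzylic bromide from ionising, so substitution stays intramolecular. The enol form of 8 is expected to be air-sensitive at C5, so it is isolated under argon and used promptly.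

Step 4
Reactants: 8 racemic 2-(1H-pyrrol-2-yl)-5-[4-(tosyloxy)phenyl]oxazol-4(5H)-one
Product: 9 4-[4-chloro-2-(1H-pyrrol-2-yl)oxazol-5-yl]phenyl 4-methylbenzenesulfonate
Conditions: POCl3, PhNEt2, Et4NCl, MeCN, 80 °C
Reagents that add atoms: phosphoryl chloride, O=P(Cl)(Cl)Cl
Why: Proposed new method: the 4-hydroxyoxazole tautomer of 8 is O-phosphorylated by POCl3, protonation at C5 (or reaction through the 5H tautomer) gives a 2-azaallyl cation stabilised by O1 and by the electron-rich pyrrol-2-yl group at C2, chloride adds at C4, and loss of dichlorophosphate and of H5 leaves the aromatic 4-chlorooxazole; the closest known reaction type is the POCl3 deoxychlorination of thiazol-4(5H)-ones, pyrazolones and 2-pyridones to the corresponding chloro heteroarenes, and the added chloride salt and dilution in MeCN are meant to let chloride capture outrun attack by the free pyrrole of a second molecule.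

Step 5
Reactants: 9 4-[4-chloro-2-(1H-pyrrol-2-yl)oxazol-5-yl]phenyl 4-methylbenzenesulfonate
Product: 10 4-[4-chloro-2-(3,4,5-trichloro-1H-pyrrol-2-yl)oxazol-5-yl]phenyl 4-methylbenzenesulfonate
Conditions: NCS (3.1 equiv), DMF, 0 °C to 50 °C; then Na2S2O3 (aq)
Reagents that add atoms: N-chlorosuccinimide, O=C1CCC(=O)N1Cl
Why: Exhaustive electrophilic aromatic chlorination of the pyrrole at C5, C4 and C3; the oxazole has no free position and the sulfonate-deactivated benzene ring is inert to NCS, so only the amount of reagent has to be controlled, and the reductive quench returns any N-chloro species.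

Step 6
Reactants: 10 4-[4-chloro-2-(3,4,5-trichloro-1H-pyrrol-2-yl)oxazol-5-yl]phenyl 4-methylbenzenesulfonate
Product: 11 4-[4-chloro-2-(3,4,5-trichloro-1H-pyrrol-2-yl)oxazol-5-yl]phenol
Conditions: KOH (aq), 1,4-dioxane, 80 °C; then HCl (aq)
Reagents that add atoms: none
Why: Hydroxide cleaves the aryl sulfonate at sulfur (S–O cleavage) and releases a phenoxide that is a good leaving group because of the para oxazole; under the same conditions the acidic trichloropyrrole is present as its anion, which shields the chlorinated rings from nucleophilic attack, and the alcohol-free medium avoids an alkyl tosylate that could alkylate phenoxide or pyrrolide.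

## Compound list

1 | 4-hydroxyphenylacetic acid | O=C(O)Cc1ccc(O)cc1 | starting material
2 | 4-toluenesulfonyl chloride | Cc1ccc(S(Cl)(=O)=O)cc1 | starting material
3 | 2-[4-(tosyloxy)phenyl]acetic acid | Cc1ccc(S(=O)(=O)Oc2ccc(CC(=O)O)cc2)cc1 | intermediate
4 | 2-[4-(tosyloxy)phenyl]acetyl chloride | Cc1ccc(S(=O)(=O)Oc2ccc(CC(Cl)=O)cc2)cc1 | intermediate (not isolated)
5 | racemic 2-bromo-2-[4-(tosyloxy)phenyl]acetyl chloride | Cc1ccc(S(=O)(=O)Oc2ccc(C(Br)C(Cl)=O)cc2)cc1 | intermediate
6 | 1H-pyrrole-2-carboxamide | NC(=O)c1ccc[nH]1 | starting material
7 | racemic N-{2-bromo-2-[4-(tosyloxy)phenyl]acetyl}-1H-pyrrole-2-carboxamide | Cc1ccc(S(=O)(=O)Oc2ccc(C(Br)C(=O)NC(=O)c3ccc[nH]3)cc2)cc1 | intermediate (not isolated)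
8 | racemic 2-(1H-pyrrol-2-yl)-5-[4-(tosyloxy)phenyl]oxazol-4(5H)-one (4-hydroxyoxazole tautomer in equilibrium) | Cc1ccc(S(=O)(=O)Oc2ccc(C3OC(-c4ccc[nH]4)=NC3=O)cc2)cc1 | intermediate
9 | 4-[4-chloro-2-(1H-pyrrol-2-yl)oxazol-5-yl]phenyl 4-methylbenzenesulfonate | Cc1ccc(S(=O)(=O)Oc2ccc(-c3oc(-c4ccc[nH]4)nc3Cl)cc2)cc1 | intermediate
10 | 4-[4-chloro-2-(3,4,5-trichloro-1H-pyrrol-2-yl)oxazol-5-yl]phenyl 4-methylbenzenesulfonate | Cc1ccc(S(=O)(=O)Oc2ccc(-c3oc(-c4[nH]c(Cl)c(Cl)c4Cl)nc3Cl)cc2)cc1 | intermediate
11 | 4-[4-chloro-2-(3,4,5-trichloro-1H-pyrrol-2-yl)oxazol-5-yl]phenol | Oc1ccc(-c2oc(-c3[nH]c(Cl)c(Cl)c3Cl)nc2Cl)cc1 | target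

## Step count and risks

Total step count: 6. Longest linear sequence: 6 steps (1 to 3 to 5 to 8 to 9 to 10 to 11).

**Step 4 (proposed new method).** Two things are most likely to go wrong. The substitution may stall after O-phosphorylation, because C4 of a 4-oxyoxazole is only weakly activated toward chloride, and the enol phosphate would then revert to 8 on work-up. Alternatively, the free pyrrole of one molecule may attack the activated oxazolone of another in a Vilsmeier-type self-condensation.

The fallback uses known chemistry and sets out from 8:
- Sulfonylation of the enol with PhNTf2 and Et3N in CH2Cl2 should give 2-(1H-pyrrol-2-yl)-5-[4-(tosyloxy)phenyl]oxazol-4-yl trifluoromethanesulfonate F1.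
- Palladium-catalysed formate reduction (Pd(OAc)2, 1,1'-bis(diphenylphosphino)ferrocene, HCO2H, Et3N, DMF, 60 °C) removes the triflate and leaves the aryl tosylate untouched, giving 4-[2-(1H-pyrrol-2-yl)oxazol-5-yl]phenyl 4-methylbenzenesulfonate F2.
- Exhaustive chlorination with NCS (4.1 equiv, DMF, 60 °C) at the three pyrrole positions and at oxazole C4 then comes back to the route at 10, bypassing 9.

The price is that the sluggish C4 chlorination is then the last electrophilic event.

**Step 3 (key step).** The likely failures are:
- dehydration of the primary amide to the nitrile through the O-acyl isoimide;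
- loss of the acid chloride by ketene formation, or quaternisation of pyridine at the benzylic bromide;
- autoxidation of the enol form of 8 at C5 during isolation.

The fallback reverses the roles of the two partners and sets out from 5. Addition of 5 to cold concentrated aqueous NH3 in THF (−20 °C, where acyl substitution outruns bromide displacement) should give racemic 2-bromo-2-[4-(tosyloxy)phenyl]acetamide F3. This is acylated without base in hot toluene by freshly prepared 1H-pyrrole-2-carbonyl chloride F4, an acylating agent with neither an α-hydrogen nor an α-leaving group. The product is the same imide 7, and closure with NaF in DMF under argon comes back to the route at 8.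

**Step 5.** Chlorination may stop short at C3, the position next to the oxazole, or run on to a 2H-pyrrole once excess reagent is present. Either outcome gives mixtures that are hard to separate.

The fallback introduces the chlorines before the ring closure and sets out from 5:
- Methyl 1H-pyrrole-2-carboxylate F5 is trichlorinated with SO2Cl2 (3.3 equiv, AcOH/CHCl3) to methyl 3,4,5-trichloro-1H-pyrrole-2-carboxylate F6.
- F6 is ammonolysed (NH3 in methanol under pressure, or the aluminium amide from AlMe3 and NH4Cl if the ester is sluggish) to 3,4,5-trichloro-1H-pyrrole-2-carboxamide F7.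
- F7 is acylated by 5 in hot toluene without base to racemic N-{2-bromo-2-[4-(tosyloxy)phenyl]acetyl}-3,4,5-trichloro-1H-pyrrole-2-carboxamide F8.
- F8 is closed thermally in refluxing 1,4-dioxane under a nitrogen sweep, again without base, so that the acidic trichloropyrrole N–H stays protonated and cannot alkylate at nitrogen. This gives racemic 5-[4-(tosyloxy)phenyl]-2-(3,4,5-trichloro-1H-pyrrol-2-yl)oxazol-4(5H)-one F9.
- Deoxychlorination of F9 under the conditions of step 4 comes back to the route at 10.

**Step 6.** Hydroxide may attack the heterocycles (ring opening at oxazole C2 or displacement of a ring chlorine) if S–O cleavage proves slow and needs forcing.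

The fallback changes the protecting group at the stage of 9, so that the last step is a mild methanolysis:
- 9 is detosylated with aqueous KOH in 1,4-dioxane, before the pyrrole carries any chlorine, to 4-[4-chloro-2-(1H-pyrrol-2-yl)oxazol-5-yl]phenol F10.
- Acetylation (Ac2O, pyridine) gives 4-[4-chloro-2-(1H-pyrrol-2-yl)oxazol-5-yl]phenyl acetate F11.
- NCS (3.1 equiv, DMF) chlorinates the pyrrole, which is far more reactive than the acetoxyphenyl ring, to 4-[4-chloro-2-(3,4,5-trichloro-1H-pyrrol-2-yl)oxazol-5-yl]phenyl acetate F12.
- K2CO3 in methanol at rt removes the acetate and comes back to the route at 11.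

## Further compounds

F1 | step 4 | 2-(1H-pyrrol-2-yl)-5-[4-(tosyloxy)phenyl]oxazol-4-yl trifluoromethanesulfonate | Cc1ccc(S(=O)(=O)Oc2ccc(-c3oc(-c4ccc[nH]4)nc3OS(=O)(=O)C(F)(F)F)cc2)cc1
F2 | step 4 | 4-[2-(1H-pyrrol-2-yl)oxazol-5-yl]phenyl 4-methylbenzenesulfonate | Cc1ccc(S(=O)(=O)Oc2ccc(-c3cnc(-c4ccc[nH]4)o3)cc2)cc1
F3 | step 3 | racemic 2-bromo-2-[4-(tosyloxy)phenyl]acetamide | Cc1ccc(S(=O)(=O)Oc2ccc(C(Br)C(N)=O)cc2)cc1
F4 | step 3 | 1H-pyrrole-2-carbonyl chloride | O=C(Cl)c1ccc[nH]1
F5 | step 5 | methyl 1H-pyrrole-2-carboxylate | COC(=O)c1ccc[nH]1
F6 | step 5 | methyl 3,4,5-trichloro-1H-pyrrole-2-carboxylate | COC(=O)c1[nH]c(Cl)c(Cl)c1Cl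
F7 | step 5 | 3,4,5-trichloro-1H-pyrrole-2-carboxamide | NC(=O)c1[nH]c(Cl)c(Cl)c1Cl
F8 | step 5 | racemic N-{2-bromo-2-[4-(tosyloxy)phenyl]acetyl}-3,4,5-trichloro-1H-pyrrole-2-carboxamide | Cc1ccc(S(=O)(=O)Oc2ccc(C(Br)C(=O)NC(=O)c3[nH]c(Cl)c(Cl)c3Cl)cc2)cc1
F9 | step 5 | racemic 5-[4-(tosyloxy)phenyl]-2-(3,4,5-trichloro-1H-pyrrol-2-yl)oxazol-4(5H)-one | Cc1ccc(S(=O)(=O)Oc2ccc(C3OC(-c4[nH]c(Cl)c(Cl)c4Cl)=NC3=O)cc2)cc1
F10 | step 6 | 4-[4-chloro-2-(1H-pyrrol-2-yl)oxazol-5-yl]phenol | Oc1ccc(-c2oc(-c3ccc[nH]3)nc2Cl)cc1
F11 | step 6 | 4-[4-chloro-2-(1H-pyrrol-2-yl)oxazol-5-yl]phenyl acetate | CC(=O)Oc1ccc(-c2oc(-c3ccc[nH]3)nc2Cl)cc1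
F12 | step 6 | 4-[4-chloro-2-(3,4,5-trichloro-1H-pyrrol-2-yl)oxazol-5-yl]phenyl acetate | CC(=O)Oc1ccc(-c2oc(-c3[nH]c(Cl)c(Cl)c3Cl)nc2Cl)cc1
A1 | alternative 1 | 1-[5-(4-methoxyphenyl)oxazol-2-yl]ethan-1-one oxime | COc1ccc(-c2cnc(C(C)=NO)o2)cc1
A2 | alternative 1 | acetylene | C#C
A3 | alternative 1 | 5-(4-methoxyphenyl)-2-(1H-pyrrol-2-yl)oxazole | COc1ccc(-c2cnc(-c3ccc[nH]3)o2)cc1
A4 | alternative 2 | 4-hydroxybenzaldehyde | O=Cc1ccc(O)cc1
A5 | alternative 2 | tosylmethyl isocyanide | Cc1ccc(S(=O)(=O)C[N+]#[C-])cc1
A6 | alternative 2 | 4-(oxazol-5-yl)phenol | Oc1ccc(-c2cnco2)cc1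
A7 | alternative 3 | 4-(1H-1,2,3-triazol-4-yl)phenyl 4-methylbenzenesulfonate | Cc1ccc(S(=O)(=O)Oc2ccc(-c3c[nH]nn3)cc2)cc1
A8 | alternative 3 | 3,4,5-trichloro-1H-pyrrole-2-carbonyl chloride | O=C(Cl)c1[nH]c(Cl)c(Cl)c1Cl
A9 | alternative 3 | 4-[2-(3,4,5-trichloro-1H-pyrrol-2-yl)oxazol-5-yl]phenyl 4-methylbenzenesulfonate | Cc1ccc(S(=O)(=O)Oc2ccc(-c3cnc(-c4[nH]c(Cl)c(Cl)c4Cl)o3)cc2)cc1
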